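The butane chain C1–C4 with its erythro methyl pair (C1 on syringyl ring B, C4 on guaiacyl ring A) is the skeleton of meso-2,3-dimethylsuccinic acid, so both benzylic carbons are treated as former carboxyl carbons. Enantioselective opening of the cis anhydride by a ring A zinc reagent fixes both stereocentres. After deoxygenation the remaining carboxyl carbon, C1, is joined to the ring B carbon para to the phenol oxygen in the key step, a palladium-catalysed Negishi acylation of the acid chloride (ring A plus four-carbon chain) with the ring B arylzinc; it exploits that C1, a chain terminus, can stand at the acyl level. Reduction of the ketone and loss of two benzyl groups finish the route.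

Key step: step 5

Assumption: the enantiomer of the TADDOL-derived phosphoramidite ligand in step 2 is the one that opens the anhydride to the (2S,3R) keto acid 6; the sense of induction is to be confirmed on the first run, and the mirror-image ligand is equally accessible.

Step 1
Reactants: 1 meso-2,3-dimethylsuccinic acid
Product: 2 cis-2,3-dimethylsuccinic anhydride
Conditions: AcCl, reflux; evaporate
Reagents that add atoms: none
Why: Cyclodehydration of a 1,4-diacid to the five-membered anhydride through a mixed anhydride with acetyl chloride; the mild conditions should keep the cis (meso) arrangement of the two methyl groups.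

Step 2
Reactants: 2 cis-2,3-dimethylsuccinic anhydride; 3 1-(benzyloxy)-4-bromo-2-methoxybenzene
Product: 6 (2S,3R)-4-[4-(benzyloxy)-3-methoxyphenyl]-2,3-dimethyl-4-oxobutanoic acid, via aryllithium 4 (not isolated), via arylzinc triflate 5 (not isolated)
Conditions: 3, n-BuLi, THF, −78 °C; Zn(OTf)2, −78 °C → rt; then 2, [Rh(cod)Cl]2 (4 mol %), TADDOL-derived N,N-dimethylphosphoramidite ligand (8 mol %), DMF, 50 °C; aq. HCl
Reagents that add atoms: none
Why: Rhodium-catalysed enantioselective desymmetrisation of a meso anhydride with an arylzinc reagent (an acyl cross-coupling of the Negishi type): the chiral monovalent rhodium complex inserts into one of the two enantiotopic acyl–oxygen bonds, and aryl transfer from zinc followed by reductive elimination gives the aryl ketone, so the ligand sets the absolute configuration of both stereocentres at once while their erythro relationship comes from the meso substrate.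

Step 3
Reactants: 6 (2S,3R)-4-[4-(benzyloxy)-3-methoxyphenyl]-2,3-dimethyl-4-oxobutanoic acid
Product: 7 (2S,3S)-4-[4-(benzyloxy)-3-methoxyphenyl]-2,3-dimethylbutanoic acid
Conditions: Et3SiH (4 equiv), TFA–CH2Cl2, 0 °C → rt
Reagents that add atoms: none
Why: Ionic hydrogenation of an aryl ketone activated by the para benzyloxy group, in which hydride from the silane adds to the protonated carbonyl and then to the p-alkoxybenzyl cation; the carboxylic acid, the benzyl ether and both stereocentres should remain untouched (the descriptor at C3 changes only through the priority rules).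

Step 4
Reactants: 8 4-bromo-2,6-dimethoxyphenol
Product: 9 2-(benzyloxy)-5-bromo-1,3-dimethoxybenzene
Conditions: BnBr, K2CO3, DMF, rt
Reagents that add atoms: benzyl bromide, BrCc1ccccc1
Why: Williamson ether synthesis, the phenoxide displacing bromide from benzyl bromide in an SN2 reaction while the aryl bromide stays inert.

Step 5
Reactants: 7 (2S,3S)-4-[4-(benzyloxy)-3-methoxyphenyl]-2,3-dimethylbutanoic acid; 9 2-(benzyloxy)-5-bromo-1,3-dimethoxybenzene
Product: 13 (2S,3S)-1-[4-(benzyloxy)-3,5-dimethoxyphenyl]-4-[4-(benzyloxy)-3-methoxyphenyl]-2,3-dimethylbutan-1-one, via acid chloride 10 (not isolated), via aryllithium 11 (not isolated), via arylzinc chloride 12 (not isolated)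
Conditions: 7, (COCl)2, DMF (cat.), CH2Cl2, 0 °C → rt, evaporate; 9, n-BuLi, THF, −78 °C, then ZnCl2, → 0 °C; combine, Pd(PPh3)4 (5 mol %), THF, 0 °C → rt
Reagents that add atoms: none
Why: Oxalyl chloride with catalytic DMF turns acid 7 into acid chloride 10; zerovalent palladium inserts into its acyl–chlorine bond, the ring B aryl group passes from arylzinc chloride 12 to the acyl complex of divalent palladium, and reductive elimination forms the bond between the carbonyl carbon (C1 of the chain, the later benzylic CH2) and C1 of ring B. The closest known reaction type is the Negishi acylation, the palladium-catalysed ketone synthesis from acid chlorides and organozinc halides. No ring is closed and no new stereocentre is formed; the two existing centres are carried through unchanged. The step needs site selectivity on ring B, single addition and retention at the alpha carbon C2: the bromine position in 9, para to the protected phenol oxygen, fixes the site, whereas Friedel–Crafts acylation of a 1,2,3-trioxygenated benzene would go to the carbon next to an oxygen; the arylzinc reagent does not add to the ketone formed; and the absence of amine base together with the low basicity of the zinc reagent should prevent ketene formation or enolisation at C2. Transmetalation at 0 °C is expected to outrun decarbonylation of the acylpalladium species and Friedel–Crafts closure of 10 onto ring A.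

Step 6
Reactants: 13 (2S,3S)-1-[4-(benzyloxy)-3,5-dimethoxyphenyl]-4-[4-(benzyloxy)-3-methoxyphenyl]-2,3-dimethylbutan-1-one
Product: 15 4-[(2R,3S)-4-(4-hydroxy-3-methoxyphenyl)-2,3-dimethylbutyl]-2,6-dimethoxyphenol, via carbinol 14 (not isolated)
Conditions: NaBH4, EtOH–THF, 0 °C → rt; then AcOH, 10% Pd/C, H2 (3 atm), rt
Reagents that add atoms: none
Why: Hydride reduction of the aryl ketone to the benzylic carbinol followed by palladium-catalysed hydrogenolysis of the electron-rich benzylic C–OH bond and of both O-benzyl groups; the ketone is removed without exposing the alpha stereocentre to enolising acid, so both centres should keep their configuration.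

Compound list
1 | meso-2,3-dimethylsuccinic acid, (2R,3S)-2,3-dimethylbutanedioic acid | OC(=O)[C@H](C)[C@H](C)C(=O)O | starting material
2 | cis-2,3-dimethylsuccinic anhydride, (3R,4S)-3,4-dimethyloxolane-2,5-dione | O=C1[C@H](C)[C@H](C)C(=O)O1 | intermediate
3 | 1-(benzyloxy)-4-bromo-2-methoxybenzene | COc1cc(Br)ccc1OCc1ccccc1 | starting material
4 | [4-(benzyloxy)-3-methoxyphenyl]lithium | COc1cc([Li])ccc1OCc1ccccc1 | intermediate
5 | [4-(benzyloxy)-3-methoxyphenyl]zinc trifluoromethanesulfonate | COc1cc([Zn]OS(=O)(=O)C(F)(F)F)ccc1OCc1ccccc1 | intermediate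
6 | (2S,3R)-4-[4-(benzyloxy)-3-methoxyphenyl]-2,3-dimethyl-4-oxobutanoic acid | COc1cc(C(=O)[C@H](C)[C@H](C)C(=O)O)ccc1OCc1ccccc1 | intermediate
7 | (2S,3S)-4-[4-(benzyloxy)-3-methoxyphenyl]-2,3-dimethylbutanoic acid | COc1cc(C[C@H](C)[C@H](C)C(=O)O)ccc1OCc1ccccc1 | intermediate
8 | 4-bromo-2,6-dimethoxyphenol | COc1cc(Br)cc(OC)c1O | starting material
9 | 2-(benzyloxy)-5-bromo-1,3-dimethoxybenzene | COc1cc(Br)cc(OC)c1OCc1ccccc1 | intermediate
10 | (2S,3S)-4-[4-(benzyloxy)-3-methoxyphenyl]-2,3-dimethylbutanoyl chloride | COc1cc(C[C@H](C)[C@H](C)C(Cl)=O)ccc1OCc1ccccc1 | intermediate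
11 | [4-(benzyloxy)-3,5-dimethoxyphenyl]lithium | COc1cc([Li])cc(OC)c1OCc1ccccc1 | intermediate
12 | [4-(benzyloxy)-3,5-dimethoxyphenyl]zinc chloride | COc1cc([Zn]Cl)cc(OC)c1OCc1ccccc1 | intermediate
13 | (2S,3S)-1-[4-(benzyloxy)-3,5-dimethoxyphenyl]-4-[4-(benzyloxy)-3-methoxyphenyl]-2,3-dimethylbutan-1-one | COc1cc(C[C@H](C)[C@H](C)C(=O)c2cc(OC)c(OCc3ccccc3)c(OC)c2)ccc1OCc1ccccc1 | intermediate
14 | (2S,3S)-1-[4-(benzyloxy)-3,5-dimethoxyphenyl]-4-[4-(benzyloxy)-3-methoxyphenyl]-2,3-dimethylbutan-1-ol, both C1 epimers | COc1cc(C[C@H](C)[C@H](C)C(O)c2cc(OC)c(OCc3ccccc3)c(OC)c2)ccc1OCc1ccccc1 | intermediate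
15 | 4-[(2R,3S)-4-(4-hydroxy-3-methoxyphenyl)-2,3-dimethylbutyl]-2,6-dimethoxyphenol | COc1cc(C[C@H](C)[C@H](C)Cc2cc(OC)c(O)c(OC)c2)ccc1O | target

Total step count: 6. Longest linear sequence: 5 steps (steps 1, 2, 3, 5 and 6); step 4 is a side branch.

Steps most likely to fail

Step 5 (key step). Three processes could spoil it: loss of configuration at C2 of the acid chloride by ketene formation or enolisation, zinc-salt-promoted Friedel–Crafts ring closure of the acid chloride onto ring A, and decarbonylation at palladium before transmetalation. The fallback sets out from 7 and comes back at 15, forming the same bond at the methylene level so that no acyl electrophile and no ketone are involved. Acid 7 would be reduced with BH3·THF to the primary alcohol F1. Iodine, PPh3 and imidazole (Appel reaction) would convert it into the primary iodide F2. Zinc dust with LiCl in THF would insert to give the alkylzinc iodide F3, which would be coupled with aryl bromide 9 under Pd(OAc)2 and SPhos (Negishi coupling of an sp3 carbon with an aryl bromide) to the bis(benzyl) ether F4. Hydrogenolysis (H2, Pd/C, EtOAc–EtOH) would then give 15.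

Step 2. Selection between the two enantiotopic acyl–oxygen bonds may be insufficient, or transmetalation of the oxygen-rich arylzinc may be slow, so that enantiomeric purity or conversion falls short. The fallback sets out from 2 and comes back at 7, separating the asymmetric step from the carbon–carbon bond formation. Anhydride 2 would be opened by cinchona-alkaloid-mediated methanolysis (quinidine or quinine, whichever pseudo-enantiomer gives the required sense, MeOH, toluene, −55 °C) to the hemiester F5. Oxalyl chloride would give the ester acid chloride F6, which would undergo palladium-catalysed acylation with arylzinc triflate 5 (Pd(PPh3)4, THF) to the keto ester F7. Et3SiH in TFA would remove the ketone oxygen to give the methyl ester F8, and LiOH in aqueous THF would hydrolyse it to 7.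

Step 3. The benzyl ether may be cleaved in TFA, or the benzylic cation may lose a proton to a styrene before hydride capture, which would scramble C3. The fallback sets out from 6 and comes back at 7. Hydrogenolysis over Pd/C (H2, AcOH, rt) would remove the ketone oxygen on the metal surface without a free cation, and the benzyl group with it, giving the phenol acid F9. BnBr and K2CO3 in DMF would then benzylate phenol and acid to the benzyl ester benzyl ether F10, and LiOH in aqueous THF would free acid 7.

Further compounds
F1 | step 5 | (2S,3S)-4-[4-(benzyloxy)-3-methoxyphenyl]-2,3-dimethylbutan-1-ol | COc1cc(C[C@H](C)[C@H](C)CO)ccc1OCc1ccccc1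
F2 | step 5 | 1-(benzyloxy)-4-[(2S,3S)-4-iodo-2,3-dimethylbutyl]-2-methoxybenzene | COc1cc(C[C@H](C)[C@H](C)CI)ccc1OCc1ccccc1
F3 | step 5 | [(2S,3S)-4-[4-(benzyloxy)-3-methoxyphenyl]-2,3-dimethylbutyl]zinc iodide | COc1cc(C[C@H](C)[C@H](C)C[Zn]I)ccc1OCc1ccccc1
F4 | step 5 | 2-(benzyloxy)-5-[(2R,3S)-4-[4-(benzyloxy)-3-methoxyphenyl]-2,3-dimethylbutyl]-1,3-dimethoxybenzene | COc1cc(C[C@H](C)[C@H](C)Cc2cc(OC)c(OCc3ccccc3)c(OC)c2)ccc1OCc1ccccc1
F5 | step 2 | (2R,3S)-4-methoxy-2,3-dimethyl-4-oxobutanoic acid | OC(=O)[C@H](C)[C@H](C)C(=O)OC
F6 | step 2 | methyl (2S,3R)-4-chloro-2,3-dimethyl-4-oxobutanoate | ClC(=O)[C@H](C)[C@H](C)C(=O)OC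
F7 | step 2 | methyl (2S,3R)-4-[4-(benzyloxy)-3-methoxyphenyl]-2,3-dimethyl-4-oxobutanoate | COc1cc(C(=O)[C@H](C)[C@H](C)C(=O)OC)ccc1OCc1ccccc1
F8 | step 2 | methyl (2S,3S)-4-[4-(benzyloxy)-3-methoxyphenyl]-2,3-dimethylbutanoate | COc1cc(C[C@H](C)[C@H](C)C(=O)OC)ccc1OCc1ccccc1
F9 | step 3 | (2S,3S)-4-(4-hydroxy-3-methoxyphenyl)-2,3-dimethylbutanoic acid | COc1cc(C[C@H](C)[C@H](C)C(=O)O)ccc1O
F10 | step 3 | benzyl (2S,3S)-4-[4-(benzyloxy)-3-methoxyphenyl]-2,3-dimethylbutanoate | COc1cc(C[C@H](C)[C@H](C)C(=O)OCc2ccccc2)ccc1OCc1ccccc1
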